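**Plan**

1. Atoms are numbered C1–C20 in the order of the target SMILES. Retrosynthesis: C16–C17 is cut first (methyl addition to a C16 ketone); then C11–C18 and C13–C14 are cut together, opening rings B and C at once to a norbornane with an (E)-bromoalkene chain on C8 and a 2-silyloxydiene on C19.
2. The enabling feature is ring C (C11, C13, C14, C15, C16, C18). As a C15=C16 enol ether it is a cyclohexene, its C13 bromide is cis to the C12 methyl on quaternary C11, and it is trans-fused along C11–C18 to ring B (C8, C9, C10, C11, C18, C19), whose remaining atoms form a four-atom tether held by the bicycle.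
3. Further cuts: C19–C18 (exo alkylation of a C20 ketone enolate); C8–C4 and C6–C5 (Diels–Alder of a 2-silyloxycyclopentadiene with a chiral acrylimide); C8–C9 (Grignard addition to 3-ethoxycyclopentenone).
4. Forward order: bromoalkenyl chain, cyclopentenone, norbornane core, isopropyl group, C19 side chain and vinyl ketone, bis-silylation, rings B and C together, C17 methyl.
5. Stereochemistry: C4, C6 and C8 (absolute) from the (S)-4-benzyloxazolidinone in the endo Diels–Alder step; C19 and C20 from exo attack on the norbornanone; C11, C13 and C18 from the alkene geometry and the chair-folded tether; C16 from methyl addition anti to the axial C12 methyl.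

Key step: step 15

Remark: exo means on the side of the C7 methylene bridge. Small carbon reagents (Me3Al, MeLi, the Wittig salt, the bromoacetamide, vinylmagnesium bromide) are numbered as starting materials. In names of bicyclic compounds the locants are those of bicyclo[2.2.1]heptane with the oxygen-bearing carbon as C-2 (C-2 = target C20, C-3 = C19, C-4 = C8, C-5 = C4).

**Step 1**
Reactants: 1 but-3-yn-1-ol; 2 trimethylaluminium
Product: 4 (3E)-4-bromo-3-methylbut-3-en-1-ol, via alkenylalane 3 (not isolated)
Conditions: Me3Al (3 equiv), Cp2ZrCl2 (0.25 equiv), CH2Cl2, 0 → 23 °C; then NBS, THF, −30 → 0 °C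
Reagents that add atoms: trimethylaluminium (2), C[Al](C)C; N-bromosuccinimide, O=C1CCC(=O)N1Br
Why: Zirconium-catalysed carboalumination (Negishi) adds methyl and aluminium syn across the alkyne with aluminium at the terminus, and bromodealumination with retention should give the (E)-bromoalkene in which Br is cis to the methyl group.

**Step 2**
Reactants: 4 (3E)-4-bromo-3-methylbut-3-en-1-ol
Product: 5 (1E)-1,4-dibromo-2-methylbut-1-ene
Conditions: CBr4, PPh3, CH2Cl2, 0 °C
Reagents that add atoms: carbon tetrabromide, BrC(Br)(Br)Br
Why: Appel bromination converts the primary alcohol to the bromide under neutral conditions that leave the alkenyl bromide untouched.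

**Step 3**
Reactants: 5 (1E)-1,4-dibromo-2-methylbut-1-ene; 6 3-ethoxycyclopent-2-en-1-one
Product: 9 3-[(3E)-4-bromo-3-methylbut-3-en-1-yl]cyclopent-2-en-1-one, via Grignard reagent 7 (not isolated), via tertiary allylic alcohol 8 (not isolated)
Conditions: Mg, THF, 23 °C; 6, 0 °C; then 1 M HCl, 0 °C
Reagents that add atoms: none
Why: Stork–Danheiser sequence, in which magnesium should insert into the primary sp3 C–Br bond much faster than into the hindered alkenyl C–Br bond, and 1,2-addition to the vinylogous ester followed by acid hydrolysis with loss of ethanol transposes the carbonyl to give the 3-substituted enone.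

**Step 4**
Reactants: 9 3-[(3E)-4-bromo-3-methylbut-3-en-1-yl]cyclopent-2-en-1-one
Product: 11 2-(triisopropylsilyloxy)cyclopenta-1,3-diene carrying the bromoalkenyl chain on C-4, via lithium dienolate 10 (not isolated)
Conditions: LDA, THF, −78 °C; TIPSOTf, −78 → −40 °C; cold non-acidic work-up, used at once
Reagents that add atoms: triisopropylsilyl trifluoromethanesulfonate, CC(C)[Si](OS(=O)(=O)C(F)(F)F)(C(C)C)C(C)C
Why: Kinetic deprotonation of the α′-methylene (future C6) gives the cross-conjugated dienolate, and O-silylation traps it as the 2-silyloxydiene before 1,5-hydrogen shifts can scramble the ring double bonds.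

**Step 5**
Reactants: 12 (4S)-4-benzyl-1,3-oxazolidin-2-one; 13 prop-2-enoyl chloride
Product: 15 (4S)-4-benzyl-3-(prop-2-enoyl)-1,3-oxazolidin-2-one, via bromomagnesium amide 14 (not isolated)
Conditions: MeMgBr, THF, 0 °C; 13, −78 → 0 °C
Reagents that add atoms: prop-2-enoyl chloride (13), C=CC(=O)Cl
Why: N-acylation of the metalated oxazolidinone is the standard route to the chiral acrylimide, and the magnesium salt and low temperature limit polymerisation.

**Step 6**
Reactants: 11 silyloxydiene; 15 (4S)-4-benzyl-3-(prop-2-enoyl)-1,3-oxazolidin-2-one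
Product: 16 endo Diels–Alder adduct (norbornene TIPS enol ether with the imide 5-endo and the chain on bridgehead C-4)
Conditions: Me2AlCl (1.4 equiv), CH2Cl2, −78 °C; pH 7 buffer work-up
Reagents that add atoms: none
Why: Auxiliary-controlled, Lewis-acid-promoted Diels–Alder reaction (Evans), in which the benzyl group of the aluminium-chelated s-cis acrylimide shields one face so that the diene adds endo to the opposite Cα face, while the silyloxy group ("para") and the alkyl-bearing diene terminus ("ortho") both direct the acyl-bearing carbon to that terminus, setting C4 (endo acyl), C6 and the quaternary bridgehead C8 together.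

**Step 7**
Reactants: 16 Diels–Alder adduct
Product: 17 5-endo carboxylic acid (TIPS enol ether retained)
Conditions: LiOH, H2O2, THF/H2O, 0 °C; Na2SO3; HCl to pH 4, 0 °C
Reagents that add atoms: hydrogen peroxide, OO
Why: Lithium hydroperoxide attacks the exocyclic imide carbonyl selectively even in hindered cases, releasing the acid and the recoverable auxiliary without touching the TIPS enol ether or epimerising C4.

**Step 8**
Reactants: 17 carboxylic acid; 18 methyllithium
Product: 20 5-endo methyl ketone (TIPS enol ether retained), via dilithium gem-diolate 19 (not isolated)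
Conditions: MeLi (3 equiv), Et2O, −78 → 0 °C; inverse quench into cold aq. NH4Cl
Reagents that add atoms: methyllithium (18), [Li]C
Why: Addition of methyllithium to the lithium carboxylate stops at the gem-diolate, so the methyl ketone is released only on the buffered quench and no tertiary alcohol forms.

**Step 9**
Reactants: 20 methyl ketone; 21 methyltriphenylphosphonium bromide
Product: 23 5-endo-isopropenyl norbornan-2-one, via isopropenyl silyl enol ether 22 (not isolated)
Conditions: Ph3PCH3Br, KOtBu, THF, 23 → 50 °C; then 2 M HCl, THF, 23 °C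
Reagents that add atoms: methyltriphenylphosphonium bromide (21), C[P+](c1ccccc1)(c1ccccc1)c1ccccc1.[Br-]
Why: Wittig methylenation of a methyl ketone on a ring methine next to a quaternary carbon (as in 20-oxo steroids) should proceed without epimerising that methine (C4), and the acid work-up then hydrolyses the silyl enol ether to the C20 ketone.

**Step 10**
Reactants: 23 isopropenyl ketone
Product: 24 5-endo-isopropyl norbornan-2-one
Conditions: KO2CN=NCO2K (excess, portionwise), AcOH, MeOH/CH2Cl2, 23 °C
Reagents that add atoms: none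
Why: Diimide reduction is selective for the 1,1-disubstituted isopropenyl alkene over the trisubstituted bromoalkene and, unlike catalytic hydrogenation, cannot cleave the C–Br bond, and the azodicarboxylate source is compatible with the ketone.

**Step 11**
Reactants: 24 isopropyl ketone; 25 2-bromo-N-methoxy-N-methylacetamide
Product: 27 3-exo-(Weinreb acetamido-methyl) ketone, via lithium enolate 26 (not isolated)
Conditions: LDA, THF, −78 °C; 25, DMPU, −78 → −20 °C
Reagents that add atoms: 2-bromo-N-methoxy-N-methylacetamide (25), CON(C)C(=O)CBr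
Why: The ketone can enolise only toward C19 (C6 is a bridgehead), and the norbornanone enolate is alkylated from the exo face because the endo face is screened by the bicycle and the endo isopropyl group, which sets C19 with the side chain exo.

**Step 12**
Reactants: 27 keto amide
Product: 28 2-endo-hydroxy amide
Conditions: NaBH4, MeOH, 0 °C
Reagents that add atoms: none
Why: A small hydride attacks the norbornanone from the exo face (as in norcamphor and fenchone reductions), giving the endo C20 alcohol trans to the C19 side chain, while the Weinreb amide is inert to borohydride.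

**Step 13**
Reactants: 28 hydroxy amide; 29 vinylmagnesium bromide
Product: 31 hydroxy vinyl ketone, via magnesium chelate 30 (not isolated)
Conditions: CH2=CHMgBr (3.5 equiv), THF, −20 → 0 °C; inverse quench into cold 1 M HCl
Reagents that add atoms: vinylmagnesium bromide (29), C=C[Mg]Br
Why: Weinreb ketone synthesis, in which the chelated tetrahedral adduct survives until work-up so that only one vinyl group is delivered, and the acidic inverse quench keeps the liberated amine from adding to the vinyl ketone.

**Step 14**
Reactants: 31 hydroxy vinyl ketone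
Product: 32 bis-silylated triene (C20 OTBS; (Z)-2-silyloxydiene on C19; (E)-bromoalkene chain on C8)
Conditions: TBSOTf (2.5 equiv), Et3N, CH2Cl2, −78 → 0 °C
Reagents that add atoms: tert-butyldimethylsilyl trifluoromethanesulfonate, CC(C)(C)[Si](C)(C)OS(=O)(=O)C(F)(F)F
Why: Silyl triflate and amine base silylate the alcohol and soft-enolise the ketone, which has α-hydrogens only at C18, so that a single 2-silyloxydiene forms as the (Z)-enol ether (C19 anti to the vinyl group) that minimises allylic strain.

**Step 15**
Reactants: 32 bis-silylated triene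
Product: 33 tetracyclic C13 bromide with C15=C16 TBS enol ether and C20 OTBS
Conditions: PhMe (0.01 M), BHT, i-Pr2NEt (trace), base-washed sealed tube, 185 °C
Reagents that add atoms: none
Why: Concerted, suprafacial thermal [4+2] cycloaddition of the unactivated (E)-bromoalkene C11=C13 to the (Z)-2-silyloxydiene C18=C16–C15=C14; the closest known reaction type is the thermal intramolecular Diels–Alder reaction of 1,7,9-decatrienes, here with a 2-silyloxy diene and a haloalkene dienophile. Ring C (C11, C13, C14, C15, C16, C18) closes by the cycloaddition itself, and ring B (C8, C9, C10, C11, C18, C19) closes as the tether C19–C8–C9–C10 folds into a chair. C13 is fixed relative to C11 by the alkene geometry: Br is cis to the C12 methyl in the (E)-alkene and stays cis, which is the equatorial bromide, made without substitution at a neopentyl carbon. C18 is controlled by the norbornane, which holds the exo C18 and the bridgehead C9 gauche so that only one chair exists, and in that chair the diene must be equatorial at C18 because the axial position is 1,3-diaxial to the C7 bridge. With the (E)-diene equatorial, C14 lies on the side of H18, so the dienophile can only present C13 equatorial and the C12 methyl axial on the face away from C7, which gives the trans B/C fusion and the required C11 configuration. The step needs chair rather than boat folding and enough thermal reactivity; the rigid bicycle with quaternary C8 leaves few free rotors, which favours both.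

**Step 16**
Reactants: 33 tetracyclic bis-silyl compound
Product: 34 C16 ketone with free C20 endo hydroxyl
Conditions: 48% aq. HF, MeCN, 0 → 23 °C
Reagents that add atoms: none
Why: Acidic fluoride cleaves the silyl enol ether to the C16 ketone (protonation at C15) and the secondary silyl ether in one operation, so that the γ-bromo ketone is never enolised by base and the tertiary alcohol made next never meets acid; C18 stays, or settles, in the more stable trans fusion.

**Step 17**
Reactants: 34 hydroxy ketone; 18 methyllithium
Product: 35 target CNP0295684.1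
Conditions: CeCl3, MeLi (4 equiv), THF, −78 °C
Reagents that add atoms: methyllithium (18), [Li]C
Why: The weakly basic organocerium reagent adds to the hindered, enolisable ketone rather than deprotonating it, and it attacks C16 along the equatorial trajectory because the axial one is blocked by the 1,3-diaxial C12 methyl group, placing C17 equatorial and the hydroxyl axial as in the target.

**Compound list**

1 | but-3-yn-1-ol | C#CCCO | starting material
2 | trimethylaluminium | C[Al](C)C | starting material
3 | dimethyl[(1E)-4-(dimethylalumanyloxy)-2-methylbut-1-en-1-yl]alumane (formed in situ) | C[Al](C)OCC/C(C)=C/[Al](C)C | intermediate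
4 | (3E)-4-bromo-3-methylbut-3-en-1-ol | OCC/C(C)=C/Br | intermediate
5 | (1E)-1,4-dibromo-2-methylbut-1-ene | BrCC/C(C)=C/Br | intermediate
6 | 3-ethoxycyclopent-2-en-1-one | CCOC1=CC(=O)CC1 | starting material
7 | [(3E)-4-bromo-3-methylbut-3-en-1-yl]magnesium bromide (formed in situ) | Br[Mg]CC/C(C)=C/Br | intermediate
8 | 1-[(3E)-4-bromo-3-methylbut-3-en-1-yl]-3-ethoxycyclopent-2-en-1-ol (racemic carbinol, formed in situ) | CCOC1=CC(O)(CC/C(C)=C/Br)CC1 | intermediate
9 | 3-[(3E)-4-bromo-3-methylbut-3-en-1-yl]cyclopent-2-en-1-one | O=C1C=C(CC/C(C)=C/Br)CC1 | intermediate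
10 | lithium 4-[(3E)-4-bromo-3-methylbut-3-en-1-yl]cyclopenta-1,4-dien-1-olate (formed in situ) | [Li]OC1=CCC(CC/C(C)=C/Br)=C1 | intermediate
11 | ({4-[(3E)-4-bromo-3-methylbut-3-en-1-yl]cyclopenta-1,4-dien-1-yl}oxy)tri(propan-2-yl)silane | CC(C)[Si](OC1=CCC(CC/C(C)=C/Br)=C1)(C(C)C)C(C)C | intermediate
12 | (4S)-4-benzyl-1,3-oxazolidin-2-one | O=C1N[C@@H](Cc2ccccc2)CO1 | starting material
13 | prop-2-enoyl chloride | C=CC(=O)Cl | starting material
14 | N-bromomagnesio-(4S)-4-benzyl-1,3-oxazolidin-2-one (formed in situ) | Br[Mg]N1[C@@H](Cc2ccccc2)COC1=O | intermediate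
15 | (4S)-4-benzyl-3-(prop-2-enoyl)-1,3-oxazolidin-2-one | C=CC(=O)N1[C@@H](Cc2ccccc2)COC1=O | intermediate
16 | (4S)-4-benzyl-3-({4-[(3E)-4-bromo-3-methylbut-3-en-1-yl]-2-(triisopropylsilyloxy)bicyclo[2.2.1]hept-2-en-5-endo-yl}carbonyl)-1,3-oxazolidin-2-one | O=C(N1[C@@H](Cc2ccccc2)COC1=O)[C@@H]1C[C@H]2C[C@]1(CC/C(C)=C/Br)C=C2O[Si](C(C)C)(C(C)C)C(C)C | intermediate
17 | 4-[(3E)-4-bromo-3-methylbut-3-en-1-yl]-2-(triisopropylsilyloxy)bicyclo[2.2.1]hept-2-ene-5-endo-carboxylic acid | OC(=O)[C@@H]1C[C@H]2C[C@]1(CC/C(C)=C/Br)C=C2O[Si](C(C)C)(C(C)C)C(C)C | intermediate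
18 | methyllithium | [Li]C | starting material
19 | dilithium gem-diolate from 17 and methyllithium (formed in situ) | CC(O[Li])(O[Li])[C@@H]1C[C@H]2C[C@]1(CC/C(C)=C/Br)C=C2O[Si](C(C)C)(C(C)C)C(C)C | intermediate
20 | 1-{4-[(3E)-4-bromo-3-methylbut-3-en-1-yl]-2-(triisopropylsilyloxy)bicyclo[2.2.1]hept-2-en-5-endo-yl}ethan-1-one | CC(=O)[C@@H]1C[C@H]2C[C@]1(CC/C(C)=C/Br)C=C2O[Si](C(C)C)(C(C)C)C(C)C | intermediate
21 | methyltriphenylphosphonium bromide | C[P+](c1ccccc1)(c1ccccc1)c1ccccc1.[Br-] | starting material
22 | 5-endo-isopropenyl analogue of 20 (TIPS enol ether, formed in situ) | C=C(C)[C@@H]1C[C@H]2C[C@]1(CC/C(C)=C/Br)C=C2O[Si](C(C)C)(C(C)C)C(C)C | intermediate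
23 | 4-[(3E)-4-bromo-3-methylbut-3-en-1-yl]-5-endo-(prop-1-en-2-yl)bicyclo[2.2.1]heptan-2-one | C=C(C)[C@@H]1C[C@H]2C[C@]1(CC/C(C)=C/Br)CC2=O | intermediate
24 | 4-[(3E)-4-bromo-3-methylbut-3-en-1-yl]-5-endo-(propan-2-yl)bicyclo[2.2.1]heptan-2-one | CC(C)[C@@H]1C[C@H]2C[C@]1(CC/C(C)=C/Br)CC2=O | intermediate
25 | 2-bromo-N-methoxy-N-methylacetamide | CON(C)C(=O)CBr | starting material
26 | lithium enolate of 24 (C19=C20, formed in situ) | CC(C)[C@@H]1C[C@H]2C[C@]1(CC/C(C)=C/Br)C=C2O[Li] | intermediate
27 | 2-{4-[(3E)-4-bromo-3-methylbut-3-en-1-yl]-2-oxo-5-endo-(propan-2-yl)bicyclo[2.2.1]heptan-3-exo-yl}-N-methoxy-N-methylacetamide | CC(C)[C@@H]1C[C@H]2C[C@]1(CC/C(C)=C/Br)[C@H](CC(=O)N(C)OC)C2=O | intermediate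
28 | 2-{4-[(3E)-4-bromo-3-methylbut-3-en-1-yl]-2-endo-hydroxy-5-endo-(propan-2-yl)bicyclo[2.2.1]heptan-3-exo-yl}-N-methoxy-N-methylacetamide | CC(C)[C@@H]1C[C@H]2C[C@]1(CC/C(C)=C/Br)[C@H](CC(=O)N(C)OC)[C@H]2O | intermediate
29 | vinylmagnesium bromide | C=C[Mg]Br | starting material
30 | bromomagnesium tetrahedral adduct of 28 and 29 (C20 alkoxide, formed in situ) | CC(C)[C@@H]1C[C@H]2C[C@]1(CC/C(C)=C/Br)[C@H](CC(O[Mg]Br)(C=C)N(C)OC)[C@H]2O[Mg]Br | intermediate
31 | 1-{4-[(3E)-4-bromo-3-methylbut-3-en-1-yl]-2-endo-hydroxy-5-endo-(propan-2-yl)bicyclo[2.2.1]heptan-3-exo-yl}but-3-en-2-one | CC(C)[C@@H]1C[C@H]2C[C@]1(CC/C(C)=C/Br)[C@H](CC(=O)C=C)[C@H]2O | intermediate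
32 | bis-TBS triene: as 31 with 2-endo-OTBS and 3-exo-[(1Z)-2-(tert-butyldimethylsilyloxy)buta-1,3-dien-1-yl] | CC(C)[C@@H]1C[C@H]2C[C@]1(CC/C(C)=C/Br)[C@H](/C=C(\O[Si](C)(C)C(C)(C)C)C=C)[C@H]2O[Si](C)(C)C(C)(C)C | intermediate
33 | tetracyclic adduct: target skeleton with equatorial C13–Br, C15=C16 TBS enol ether, C20 endo-OTBS, trans B/C fusion | CC(C)[C@@H]1C[C@H]2C[C@@]13CC[C@]1(C)[C@@H](Br)CC=C(O[Si](C)(C)C(C)(C)C)[C@H]1[C@@H]3[C@H]2O[Si](C)(C)C(C)(C)C | intermediate
34 | tetracyclic C16 ketone with C20 endo-hydroxyl | CC(C)[C@@H]1C[C@H]2C[C@@]13CC[C@]1(C)[C@@H](Br)CCC(=O)[C@H]1[C@@H]3[C@H]2O | intermediate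
35 | CNP0295684.1 | CC(C)[C@@H]1C[C@H]2C[C@@]13CC[C@]1(C)[C@@H](Br)CC[C@@](C)(O)[C@H]1[C@@H]3[C@H]2O | target

**Step count**

Total: 17 steps. Longest linear sequence: 16 steps (steps 1–4 and 6–17; step 5 is a one-step branch).

**Steps most likely to fail**

Step 15 (the cycloaddition). The unactivated, trisubstituted bromoalkene may add more slowly than the open-chain silyl dienol ether is lost by hydrolysis, silyl migration or polymerisation at the temperature needed. Boat-type folding may also divert material to fusion isomers. Fallback: setting out from hydroxy vinyl ketone 31, O16 and O20 are tied together with di-tert-butylsilyl bis(triflate) and 2,6-lutidine under high dilution. This should give the seven-membered cyclic di-tert-butylsilylene dienol ether F1. Only the (Z)-enol can close this ring, the C19–C18 rotamer is held close to the one the chair transition state uses, and the hindered silylene should tolerate 210–230 °C in o-dichlorobenzene. Cycloaddition there should give the silylene-bridged tetracyclic adduct F2. Aqueous HF in acetonitrile removes the silylene and returns to the route at hydroxy ketone 34. In either variant a cis-fused adduct with the correct C11 and C13 centres would be corrected at C18 by acid equilibration of ketone 34.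

Step 6 (the asymmetric Diels–Alder reaction). The stoichiometric aluminium Lewis acid may desilylate the diene or stop at an open-chain Mukaiyama–Michael adduct. The diene may isomerise by 1,5-hydrogen shift before it is consumed, and a stepwise course may erode facial control. Fallback: setting out from diene 11, a catalytic enantioselective cycloaddition with achiral 3-acryloyl-1,3-oxazolidin-2-one under a much weaker Lewis acid, [Cu((R,R)-t-Bu-box)](SbF6)2 (10 mol %, CH2Cl2, −78 → −40 °C). In the square-planar chelate of this ligand enantiomer the tert-butyl group near the alkene covers the Cα re face, so the diene should add to the si face as in step 6. This should give the achiral-imide adduct F3. Lithium hydroperoxide cleavage of F3 rejoins the route at acid 17.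

Step 11 (C19 alkylation). The enolate next to the quaternary bridgehead may be alkylated slowly, and proton transfer from the acidic α-bromoamide may quench it instead. Fallback: setting out from ketone 24, alkylation with allyl bromide (LDA, THF/DMPU) should give the 3-exo-allyl ketone F4. NaBH4 then gives the endo allyl alcohol F5. OsO4 (cat.)/NaIO4 with 2,6-lutidine cleaves the monosubstituted alkene in preference to the electron-poor trisubstituted bromoalkene to give the hydroxy aldehyde F6. Vinylmagnesium bromide gives the allylic alcohol F7 (both C16 epimers). MnO2 oxidises only the allylic hydroxyl and returns to the route at hydroxy vinyl ketone 31.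

**Further compounds**

F1 | step 15 | cyclic di-tert-butylsilylene dienol ether of 31 (O16–Si(t-Bu)2–O20, (Z)-enol, seven-membered ring fused at C19–C20) | CC(C)[C@@H]1C[C@H]2C[C@]1(CC/C(C)=C/Br)[C@@H]1/C=C(C=C)\O[Si](C(C)(C)C)(C(C)(C)C)O[C@H]12
F2 | step 15 | silylene-bridged tetracyclic adduct (C15=C16 enol ether, O16–Si(t-Bu)2–O20) | CC(C)[C@@H]1C[C@H]2C[C@@]13CC[C@]1(C)[C@@H](Br)CC=C4O[Si](C(C)(C)C)(C(C)(C)C)O[C@@H]2[C@H]3[C@@H]14
F3 | step 6 | 3-({4-[(3E)-4-bromo-3-methylbut-3-en-1-yl]-2-(triisopropylsilyloxy)bicyclo[2.2.1]hept-2-en-5-endo-yl}carbonyl)-1,3-oxazolidin-2-one | O=C(N1CCOC1=O)[C@@H]1C[C@H]2C[C@]1(CC/C(C)=C/Br)C=C2O[Si](C(C)C)(C(C)C)C(C)C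
F4 | step 11 | 3-exo-allyl-4-[(3E)-4-bromo-3-methylbut-3-en-1-yl]-5-endo-(propan-2-yl)bicyclo[2.2.1]heptan-2-one | CC(C)[C@@H]1C[C@H]2C[C@]1(CC/C(C)=C/Br)[C@H](CC=C)C2=O
F5 | step 11 | 3-exo-allyl-4-[(3E)-4-bromo-3-methylbut-3-en-1-yl]-5-endo-(propan-2-yl)bicyclo[2.2.1]heptan-2-endo-ol | CC(C)[C@@H]1C[C@H]2C[C@]1(CC/C(C)=C/Br)[C@H](CC=C)[C@H]2O
F6 | step 11 | 2-{4-[(3E)-4-bromo-3-methylbut-3-en-1-yl]-2-endo-hydroxy-5-endo-(propan-2-yl)bicyclo[2.2.1]heptan-3-exo-yl}acetaldehyde | CC(C)[C@@H]1C[C@H]2C[C@]1(CC/C(C)=C/Br)[C@H](CC=O)[C@H]2O
F7 | step 11 | 1-{4-[(3E)-4-bromo-3-methylbut-3-en-1-yl]-2-endo-hydroxy-5-endo-(propan-2-yl)bicyclo[2.2.1]heptan-3-exo-yl}but-3-en-2-ol (both carbinol epimers) | CC(C)[C@@H]1C[C@H]2C[C@]1(CC/C(C)=C/Br)[C@H](CC(O)C=C)[C@H]2O
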